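## Analysis of the target

The target is a tetracyclic C19 gibberellin-type lactone. Ring A (C1–C5, C10) is a cyclohexane spanned by a γ-lactone (C19 on C4, oxygen on C10). Ring B (C5, C6, C8, C9, C10) is a cyclopentane carrying the C7 acid on C6. Rings C and D form a bicyclo[3.2.1]octane with a bridgehead carbinol (C13) and an exocyclic methylene (C16=C17).

There are nine stereocentres (C2, C3, C4, C5, C6, C8, C9, C10, C13). C4, C8, C10 and C13 are fully substituted.

Read from the SMILES, the lactone bridge lies on one face of ring A and the cis C2,C3 diol on the other (C3–OH axial, C2–OH equatorial). On ring B, C4 and the lactone oxygen are cis, the C7 carboxyl is trans to C4 and cis to the C15 bridge, and H9 is anti to C15 and on the side of the lactone oxygen. Ring B is therefore trans-fused to the chair of ring C.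

Sensitive groups:
- The 13-hydroxy-16-ene unit rearranges in protic acid. Once present, it forbids ozonolysis, dihydroxylation, hydroboration and hydrogenation elsewhere.
- The C3 hydroxyl is β to the lactone carbonyl and epimerises by retro-aldol/aldol in base.
- Any carbonyl at C2 is β to the lactone oxygen and can open the lactone by elimination.

The main difficulties are two. C9 becomes epimerisable whenever C10 is a ketone, and its preferred configuration there is not known. C10 carries its carbon substituent (C1) on the hindered face, syn to C15, with oxygen on the open face.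

The strategy rests on the C2–C3 bond of ring A. It joins two oxygen-bearing carbons; C2 is tied through C1 to C10 and C3 sits directly on quaternary C4, both held cis on the rigid lactone. Cutting it leaves two aldehydes.

## Retrosynthetic reasoning

**36 ⇒ 34.** Only two protecting groups remain at the end, the C13 methoxymethyl ether and the C7 methyl ester. They are removed last, one with a Lewis-acidic boron reagent and one by demethylation at the methyl carbon. Neither protic acid (rearrangement at C13/C16) nor hydroxide (retro-aldol at C3) is then needed.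

**34 ⇒ 33.** The C2–C3 bond is cut to the seco-ring-A dialdehyde 33. This is the only ring A bond whose formation closes the ring and creates both carbinol centres. The lactone, C4, C5 and C10 are already in place and dictate the facial course. The forward reaction is a reductive coupling of two aldehydes by divalent samarium. It has to give the cis diol on the face away from the lactone bridge and leave the lactone, ester and alkene alone.

**33 ⇒ 32 ⇒ 31 ⇒ 30 ⇒ 29.** Both aldehydes come from primary alcohols (32) in one oxidation. They are unveiled together and last, because the C2 aldehyde is β to the lactone oxygen. C4 is not left to an equilibrium. C18 and then C3 are introduced one after the other on the lactone enolate of 29, and the last electrophile enters on the convex face. C3 therefore ends syn to the C1 arm.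

**29 ⇒ 28 ⇒ 27.** The C10–O bond is cut by a retro-iodolactonisation to the C10=C1 alkylidene 27. Adding the C1–C2 unit to a C10 ketone would have to occur syn to the C15 bridge, against the normal steric course. Delivering oxygen from the C19 carboxyl, tethered through C5, is enforced by the ring and also uses the open face. C2 is carried as a protected alcohol, so no alkene chemistry is needed later in the presence of C16=C17.

**27 ⇒ 25 ⇒ 23 + 24.** The alkylidene comes from a vinyl adduct of the C10 ketone by 1,3-transposition. The facial course of the addition does not matter, since both epimers converge. A two-carbon unit is required here; a three-carbon acetal nucleophile would put one carbon too many on C10.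

**23 ⇒ 21 + 22.** The C5–C4 bond is cut to the ring B ketone 21 and a bromoacetate. The ketone is used only under kinetic conditions (irreversible enolisation at C5, then organocerium addition), so C9 is never equilibrated.

**21 ⇒ 19 ⇒ 18.** Ring B is opened at C5–C6. The forward step is an intramolecular ester enolate alkylation. Its two arms are already trans on ring C, so the trans ring fusion is built in and not left to an enolisable centre.

**18 ⇒ 15 ⇒ 14.** Ring D is opened at C13–C16. The forward ketyl–alkyne cyclisation gives the bridgehead carbinol and the methylene in one step. It must come before all strong-base steps, because it removes the ring C ketone. It must come after the oxidative degradation of the allyl group (14 ⇐ 11), because the methylene would not survive that.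

**11 ⇒ 9 + 10.** The C8–C6 bond is cut. Conjugate allylation anti to the C9 side chain creates quaternary C8 with the correct relation to C9.

**9 ⇒ 6 + 7.** The C8–C15 bond is cut. Addition of a propargyl Grignard reagent to the vinylogous ester, then hydrolysis, transposes the carbonyl to C13.

**6 ⇒ 5 ⇒ 2 + 3 ⇒ 1.** The C9–C10 bond is cut by a retro-aldol. The forward catalytic asymmetric aldol sets C9, the centre from which every other stereocentre is derived. It also brings C10 and C5 at the oxidation levels needed later.

## Alternatives that were turned down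

**Alternative 1:** Rings A and B are disconnected together at C5–C10 and C3–C4. The forward step is an intramolecular Diels–Alder reaction of a 1,4-bis(silyloxy)diene (C10=C1–C2=C3) with a trisubstituted (Z)-enoate (C5=C4), tethered through C9, C8 and C6. It would give the tetracyclic cycloadduct A1.
- For it: two rings, two C–C bonds and four stereocentres (C3, C4, C5, C10) in one step, with C4 arriving complete. On bond economy at the key step it is stronger than the chosen route.
- Against it: the diene terminus C10 is fully substituted and must carry its silyloxy group inside. The dienophile is a hindered trisubstituted enoate. The step has to form adjacent fully substituted C4 and C10 with endo/exo and facial control that nothing in the tether secures. A1 also has the wrong oxidation pattern: C1=C2 alkene and no oxygen at C2, C7 at the alcohol level, C16 masked. Regio- and face-selective hydration of C1=C2 and three further adjustments would follow.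
- Comparison: the chosen route spends more steps before the key step, but sets each centre under a separate, predictable control and makes the diol directly.

**Alternative 2:** Ring D is disconnected at C8–C15 in a series with aromatic ring A. The forward step is a bridging alkylation: the C8 enolate of a benzo-fused C6 ketone displaces a bromide on a ketone arm at C13, giving the bicyclo[3.2.1]octanone A2.
- For it: the enolate alkylation is robust, the geometry of the bridge is enforced, and aromatic precursors are cheap. For ring D it is as reliable as the ketyl–alkyne closure used here.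
- Against it: it solves only ring D. A2 still needs dearomatisation of ring A with creation of quaternary C4, the C10 oxygen and the cis diol, a one-carbon homologation at C6 to bring in C7, and methylenation at C16. The benzylic C9 configuration required for this target has no handle.
- Comparison: the chosen route gets the C13 carbinol and the methylene in one step and leaves ring A to a single ring-closing step.

**Alternative 3:** Ring B and the lactone are disconnected at C9–C10 and O–C19. The forward step is an aldol addition of the C9 enolate of a C11 ketone to a ring A C10 ketone. The alkoxide then acylates on the C19 ester and gives the lactone diketone A3.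
- For it: it is convergent and carries ring A in with C4 set. The lactonisation drains the reversible aldol and fixes the lactone oxygen cis to C4 by the same ring constraint as the iodolactonisation used here. On convergence and on step count around ring B it is stronger.
- Against it: C9 is set under equilibrium through the C11 ketone, and nothing guarantees the H9 configuration of this target. The C11 oxygen must be removed again. C2 has no oxygen, so a hydroxylation next to a 3-ketone that is β to the lactone carbonyl, and two stereoselective reductions, would be needed.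
- Comparison: the chosen route fixes C9 kinetically at the start, never equilibrates it, and creates both ring A carbinols in the ring-closing step.

Key step: step 24

## Remarks on the chemistry (assumptions)

- The configuration is taken exactly as written in the SMILES: H9 anti to the C15 bridge and syn to the lactone oxygen. Every step that touches C9 is planned for that arrangement.
- Compound 3 is taken as a catalogue aldehyde.
- C10 needs a two-carbon arm (C1, C2). A Grignard reagent from 2-(2-bromoethyl)-1,3-dioxolane would deliver three carbons, so a vinyl unit is added and rearranged instead.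
- Gibberellane numbering is used for all intermediates.

## Route

Step 1
Reactants: 1 3-ethoxycyclohex-2-en-1-one
Product: 2 1-ethoxy-3-(trimethylsilyloxy)cyclohexa-1,3-diene
Conditions: LiN(i-Pr)2, THF, −78 °C; Me3SiCl, −78 °C to rt
Reagents that add atoms: chlorotrimethylsilane C[Si](C)(C)Cl
Why: Kinetic deprotonation of the vinylogous ester at the α′ carbon (the future C9) and O-silylation give the silyl dienol ether; no stereocentre is formed.

Step 2
Reactants: 2 1-ethoxy-3-(trimethylsilyloxy)cyclohexa-1,3-diene; 3 2-[(4-methoxyphenyl)methoxy]acetaldehyde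
Product: 5 (6S)-3-ethoxy-6-[(1S)-1-hydroxy-2-[(4-methoxyphenyl)methoxy]ethyl]cyclohex-2-en-1-one, via trimethylsilyl ether 4 (not isolated)
Conditions: [Cu((S,S)-Ph-pybox)](SbF6)2 (5 mol %), CH2Cl2, −78 °C; then 1 M citric acid, THF, 0 °C
Reagents that add atoms: none
Why: Catalytic enantioselective Mukaiyama aldol addition: the alkoxy aldehyde is held as a five-membered chelate on the divalent copper centre and the pybox ligand screens one face, which fixes C10; the open transition state should give the syn adduct and so set C9, the only centre carried on (C10 becomes a ketone in step 14); silyl transfer gives 4 and mild acid frees the alcohol.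

Step 3
Reactants: 5 (6S)-3-ethoxy-6-[(1S)-1-hydroxy-2-[(4-methoxyphenyl)methoxy]ethyl]cyclohex-2-en-1-one
Product: 6 (6S)-3-ethoxy-6-[(1S)-2-[(4-methoxyphenyl)methoxy]-1-[tri(propan-2-yl)silyloxy]ethyl]cyclohex-2-en-1-one
Conditions: i-Pr3SiOTf, 2,6-lutidine, CH2Cl2, 0 °C
Reagents that add atoms: tri(propan-2-yl)silyl trifluoromethanesulfonate CC(C)[Si](OS(=O)(=O)C(F)(F)F)(C(C)C)C(C)C
Why: Silylation of the secondary aldol hydroxyl with a silyl triflate and a hindered pyridine; the bulky silyl ether survives the acid, Lewis acid and base steps up to step 13.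

Step 4
Reactants: 6 (6S)-3-ethoxy-6-[(1S)-2-[(4-methoxyphenyl)methoxy]-1-[tri(propan-2-yl)silyloxy]ethyl]cyclohex-2-en-1-one; 7 3-bromoprop-1-yne
Product: 9 (4R)-4-[(1S)-2-[(4-methoxyphenyl)methoxy]-1-[tri(propan-2-yl)silyloxy]ethyl]-3-(prop-2-yn-1-yl)cyclohex-2-en-1-one, via tertiary propargyl carbinol 8 (not isolated)
Conditions: HC≡CCH2MgBr (from 7, Mg, HgCl2 cat., Et2O, 0 °C), then 6, THF, −78 to 0 °C; then 1 M HCl, THF, rt
Reagents that add atoms: none
Why: Stork–Danheiser sequence: 1,2-addition of the propargyl (allenyl) Grignard reagent to the vinylogous ester carbonyl (C8), then acid hydrolysis of the enol ether and dehydration, moves the carbonyl to C13 and places the C15–C17 propargyl group on C8; C9 is untouched.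

Step 5
Reactants: 9 (4R)-4-[(1S)-2-[(4-methoxyphenyl)methoxy]-1-[tri(propan-2-yl)silyloxy]ethyl]-3-(prop-2-yn-1-yl)cyclohex-2-en-1-one; 10 trimethyl(prop-2-en-1-yl)silane
Product: 11 (3S,4R)-4-[(1S)-2-[(4-methoxyphenyl)methoxy]-1-[tri(propan-2-yl)silyloxy]ethyl]-3-(prop-2-en-1-yl)-3-(prop-2-yn-1-yl)cyclohexan-1-one
Conditions: TiCl4, CH2Cl2, −78 °C
Reagents that add atoms: none
Why: Hosomi–Sakurai conjugate allylation: allylic strain with the C8 propargyl group turns the C9 side chain pseudo-axial, so the allyl group (C6, C7 and one carbon lost later) enters trans to it and creates quaternary C8 with the propargyl group cis to the side chain.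

Step 6
Reactants: 11 (3S,4R)-4-[(1S)-2-[(4-methoxyphenyl)methoxy]-1-[tri(propan-2-yl)silyloxy]ethyl]-3-(prop-2-en-1-yl)-3-(prop-2-yn-1-yl)cyclohexan-1-one
Product: 12 2-[(1R,2R)-2-[(1S)-2-[(4-methoxyphenyl)methoxy]-1-[tri(propan-2-yl)silyloxy]ethyl]-5-oxo-1-(prop-2-yn-1-yl)cyclohexyl]acetaldehyde
Conditions: OsO4 (2 mol %), NaIO4, 2,6-lutidine, dioxane/H2O, rt
Reagents that add atoms: osmium tetroxide O=[Os](=O)(=O)=O; sodium periodate [Na+].[O-]I(=O)(=O)=O
Why: Lemieux–Johnson cleavage: OsO4 dihydroxylates the terminal alkene much faster than it attacks the alkyne, and NaIO4 cleaves the diol to the C7 aldehyde; the aryl ether, which ozone would attack, is untouched.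

Step 7
Reactants: 12 2-[(1R,2R)-2-[(1S)-2-[(4-methoxyphenyl)methoxy]-1-[tri(propan-2-yl)silyloxy]ethyl]-5-oxo-1-(prop-2-yn-1-yl)cyclohexyl]acetaldehyde
Product: 14 methyl 2-[(1S,2R)-2-[(1S)-2-[(4-methoxyphenyl)methoxy]-1-[tri(propan-2-yl)silyloxy]ethyl]-5-oxo-1-(prop-2-yn-1-yl)cyclohexyl]acetate, via carboxylic acid 13 (not isolated)
Conditions: NaClO2, NaH2PO4, 2-methylbut-2-ene, t-BuOH/H2O, rt; then Me3SiCHN2, MeOH/toluene, 0 °C
Reagents that add atoms: sodium chlorite [Na+].[O-]Cl=O; (trimethylsilyl)diazomethane C[Si](C)(C)C=[N+]=[N-]
Why: Pinnick oxidation of the aldehyde and methylation of the acid with the diazoalkane give the C7 methyl ester without touching ketone, alkyne or ethers.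

Step 8
Reactants: 14 methyl 2-[(1S,2R)-2-[(1S)-2-[(4-methoxyphenyl)methoxy]-1-[tri(propan-2-yl)silyloxy]ethyl]-5-oxo-1-(prop-2-yn-1-yl)cyclohexyl]acetate
Product: 15 methyl 2-[5-hydroxy-6-methylidene-2-[(1S)-2-[(4-methoxyphenyl)methoxy]-1-[tri(propan-2-yl)silyloxy]ethyl]bicyclo[3.2.1]octan-1-yl]acetate (rings C and D; side chain on C9 equatorial and H9 anti to the C15–C16 bridge)
Conditions: SmI2 (2.5 equiv), HMPA, t-BuOH, THF, 0 °C
Reagents that add atoms: none
Why: Reductive ketyl–alkyne cyclisation (5-exo-dig): the C13 ketyl adds to C16 of the axial propargyl group and the vinyl radical is reduced and protonated, closing ring D with the C13 carbinol and the C16 methylene; the bridge can form only on the face of C15, which fixes C13.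

Step 9
Reactants: 15 methyl 2-[5-hydroxy-6-methylidene-2-[(1S)-2-[(4-methoxyphenyl)methoxy]-1-[tri(propan-2-yl)silyloxy]ethyl]bicyclo[3.2.1]octan-1-yl]acetate
Product: 16 methyl 2-[5-(methoxymethoxy)-6-methylidene-2-[(1S)-2-[(4-methoxyphenyl)methoxy]-1-[tri(propan-2-yl)silyloxy]ethyl]bicyclo[3.2.1]octan-1-yl]acetate
Conditions: MeOCH2Cl, i-Pr2NEt, Bu4NI (cat.), ClCH2CH2Cl, 60 °C
Reagents that add atoms: chloromethyl methyl ether COCCl
Why: Alkylation of the tertiary bridgehead alcohol under forcing amine-base conditions; the acetal shields C13–OH from the strong bases of steps 12, 15, 20 and 21.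

Step 10
Reactants: 16 methyl 2-[5-(methoxymethoxy)-6-methylidene-2-[(1S)-2-[(4-methoxyphenyl)methoxy]-1-[tri(propan-2-yl)silyloxy]ethyl]bicyclo[3.2.1]octan-1-yl]acetate
Product: 17 methyl 2-[2-[(1S)-2-hydroxy-1-[tri(propan-2-yl)silyloxy]ethyl]-5-(methoxymethoxy)-6-methylidenebicyclo[3.2.1]octan-1-yl]acetate
Conditions: DDQ, CH2Cl2/pH 7 buffer, 0 °C
Reagents that add atoms: none
Why: Oxidative removal of the 4-methoxybenzyl ether (hydride abstraction by the quinone, hydrolysis of the oxocarbenium ion) frees the C5 hydroxyl; silyl ether, acetal, ester and alkene are inert.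

Step 11
Reactants: 17 methyl 2-[2-[(1S)-2-hydroxy-1-[tri(propan-2-yl)silyloxy]ethyl]-5-(methoxymethoxy)-6-methylidenebicyclo[3.2.1]octan-1-yl]acetate
Product: 18 methyl 2-[2-[(1S)-2-iodo-1-[tri(propan-2-yl)silyloxy]ethyl]-5-(methoxymethoxy)-6-methylidenebicyclo[3.2.1]octan-1-yl]acetate
Conditions: I2, PPh3, imidazole, THF, 0 °C to rt
Reagents that add atoms: iodine II
Why: Appel-type iodination of the primary alcohol through the alkoxyphosphonium salt, under neutral conditions.

Step 12
Reactants: 18 methyl 2-[2-[(1S)-2-iodo-1-[tri(propan-2-yl)silyloxy]ethyl]-5-(methoxymethoxy)-6-methylidenebicyclo[3.2.1]octan-1-yl]acetate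
Product: 19 tricyclic ester (rings B C D): methyl 7-oate with C10 tri(propan-2-yl)silyl ether; C13 methoxymethyl ether; C16 methylidene; H9 anti to C15; C7 cis to C15
Conditions: KN(SiMe3)2, THF, −78 to 0 °C
Reagents that add atoms: none
Why: Intramolecular ester enolate alkylation (5-exo-tet) forms C5–C6 and ring B; both arms are equatorial on the ring C chair, so the ring is trans-fused, and C6 takes the pseudo-equatorial ester cis to C15, which is also the thermodynamic epimer (brief NaOMe in MeOH would correct a minor epimer).

Step 13
Reactants: 19 tricyclic ester with C10 tri(propan-2-yl)silyl ether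
Product: 20 tricyclic ester with free C10 hydroxyl (otherwise as 19)
Conditions: Bu4NF, THF, rt
Reagents that add atoms: none
Why: Fluoride cleavage of the silyl ether; the C10 hydroxyl is trans to the C7 ester across ring B and cannot lactonise.

Step 14
Reactants: 20 tricyclic ester with free C10 hydroxyl
Product: 21 tricyclic C10 ketone: methyl 7-oate; C13 methoxymethyl ether; C16 methylidene; H9 anti to C15; C7 cis to C15
Conditions: Dess–Martin periodinane, NaHCO3, CH2Cl2, 0 °C to rt
Reagents that add atoms: none
Why: Dess–Martin oxidation under buffered, non-enolising conditions gives the C10 ketone without exposing the now acidic C9–H to base.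

Step 15
Reactants: 21 tricyclic C10 ketone; 22 tert-butyl 2-bromoacetate
Product: 23 keto diester: 21 carrying CH2CO2t-Bu (C4 and C19) on C5 trans to the C7 ester
Conditions: LiN(i-Pr)2, THF, −78 °C; then 22, −78 to −40 °C
Reagents that add atoms: none
Why: Irreversible kinetic enolisation at the CH2 carbon C5 (not at the hindered ring-fusion methine C9) and SN2 alkylation; the electrophile enters trans to the C6 ester and away from the C15 bridge, which sets C5, and C9 is never equilibrated.

Step 16
Reactants: 23 keto diester; 24 ethenylmagnesium bromide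
Product: 25 tertiary allylic alcohols: C10 hydroxyl and vinyl group (C1 and C2) on C10; both C10 epimers
Conditions: CH2=CHMgBr, CeCl3, THF, −78 °C; AcOH quench at −78 °C
Reagents that add atoms: none
Why: Organocerium 1,2-addition to a hindered, enolisable ketone without proton transfer; both C10 epimers are used because C10 becomes trigonal again in the next step, and the tert-butyl ester does not acylate the alkoxide.

Step 17
Reactants: 25 tertiary allylic alcohols
Product: 27 allylic silyl ether: C10=C1 alkylidene with C2 tert-butyldimethylsilyl ether (E and Z), via primary allylic alcohol 26 (not isolated)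
Conditions: Ph3SiOReO3 (3 mol %), Et2O, 0 °C; then t-BuMe2SiCl, imidazole, DMF, rt
Reagents that add atoms: tert-butyl(chloro)dimethylsilane CC(C)(C)[Si](C)(C)Cl
Why: Oxorhenium-catalysed 1,3-transposition of allylic alcohols (allyl perrhenate, [3,3] shift) converts either epimer into the less crowded primary allylic alcohol with a trisubstituted C10=C1 alkene, and silylation of the primary hydroxyl drains the equilibrium.

Step 18
Reactants: 27 allylic silyl ether
Product: 28 iodolactone: 19,10-lactone closed; iodine on C1 (both C1 epimers); C2 silyl ether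
Conditions: I2, NaHCO3, MeCN, 0 °C, dark
Reagents that add atoms: iodine II
Why: Iodolactonisation: the carbonyl oxygen of the tert-butyl ester attacks the iodonium ion 5-exo at the tertiary carbon C10 and the tert-butyl group leaves as isobutene; the tether through C5 allows attack only on the face of C4, which is also the open face, so C10 is set with oxygen cis to C4 and the C1 arm on the C15 side.

Step 19
Reactants: 28 iodolactone
Product: 29 lactone with C10–CH2CH2OSi arm and unsubstituted C4 methylene
Conditions: Bu3SnH, AIBN (cat.), benzene, 80 °C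
Reagents that add atoms: none
Why: Radical chain dehalogenation; the secondary C1 radical is reduced faster than it can rearrange or reach the remote C16 alkene.

Step 20
Reactants: 29 lactone
Product: 30 α-methyl lactone (methyl on the convex face of C4)
Conditions: LiN(i-Pr)2, THF, −78 °C; MeI
Reagents that add atoms: iodomethane CI
Why: Lactone enolate methylation; the lactone α-CH2 is more acidic and far less hindered than C6–H of the ester, C1–H is not acidic, and the configuration formed is erased in step 21.

Step 21
Reactants: 30 α-methyl lactone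
Product: 31 hydroxymethyl lactone: quaternary C4 with C18 methyl on the concave face and C3 hydroxymethyl syn to the C1 arm
Conditions: LiN(i-Pr)2, THF, −78 °C; CH2O (gas); NH4Cl (aq)
Reagents that add atoms: formaldehyde C=O
Why: Aldol addition of the lactone enolate to monomeric formaldehyde; the electrophile enters on the convex face of the cis-fused lactone/ring B bicycle, trans to C6 on the neighbouring C5, which sets C4 with C3 syn to the C1 arm.

Step 22
Reactants: 31 hydroxymethyl lactone
Product: 32 seco-ring-A diol (C2 and C3 primary alcohols)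
Conditions: Bu4NF, AcOH, THF, 0 °C to rt
Reagents that add atoms: none
Why: Buffered fluoride cleavage of the primary silyl ether; acetic acid keeps the β-hydroxy lactone from retro-aldol loss of formaldehyde.

Step 23
Reactants: 32 seco-ring-A diol
Product: 33 seco-ring-A lactone dialdehyde (C2 and C3 aldehydes; C7 methyl ester; C13 methoxymethyl ether)
Conditions: Dess–Martin periodinane (3 equiv), NaHCO3, CH2Cl2, 0 °C; used at once
Reagents that add atoms: none
Why: Double Dess–Martin oxidation of the two primary alcohols; both aldehydes appear together, last and without amine base, because the C2 aldehyde is β to the lactone oxygen and would open the lactone by elimination.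

Step 24
Reactants: 33 seco-ring-A lactone dialdehyde
Product: 34 target as its C7 methyl ester and C13 methoxymethyl ether
Conditions: SmI2 (3 equiv), t-BuOH (2 equiv), THF, −78 to −20 °C
Reagents that add atoms: none
Why: SmI2 transfers one electron to an aldehyde, most likely the C3 aldehyde next to the lactone carbonyl, to give a samarium ketyl. The ketyl carbon adds to the carbonyl carbon of the second aldehyde while both oxygens sit on the same trivalent samarium centre; a second electron and protonation by tert-butanol give the diol. The closest known reaction type is the SmI2-promoted intramolecular pinacol coupling of 1,6-dialdehydes to cis-cyclohexane-1,2-diols. Ring A closes as a six-membered ring by 6-exo-trig attack, the acceptor oxygen staying outside the ring. C2 and C3 are set together: the samarium bridge keeps the two C–O bonds gauche, and the two-atom lactone bridge under ring A excludes the cis arrangement in which an axial C2 oxygen would point into it, leaving the cis diol with axial C3–OH and equatorial C2–OH on the open face. The step needs cis over trans-diequatorial, open face over lactone face, and aldehyde over lactone, ester and alkene. The rigid cis-fused lactone, which holds the C1 and C3 arms 1,3-cis, serves the first two, and the last holds because SmI2 without HMPA or amine/water additives does not reduce lactones, esters or isolated alkenes. Low temperature and the absence of base keep the β-acyloxy aldehyde from eliminating.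

Step 25
Reactants: 34 target as its C7 methyl ester and C13 methoxymethyl ether
Product: 35 methyl ester of the target (C13 hydroxyl free)
Conditions: Me2BBr, CH2Cl2, −78 °C; then NaHCO3 (aq), THF
Reagents that add atoms: none
Why: Boron-mediated cleavage of the methoxymethyl acetal at low temperature (bromide opens the activated acetal, the bromomethyl ether is hydrolysed on work-up); no protic acid is present, so the 13-hydroxy-16-ene unit does not rearrange, and lactone and ester are untouched.

Step 26
Reactants: 35 methyl ester of the target
Product: 36 CNP0265952.3 (target)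
Conditions: n-PrSLi, HMPA, rt; then 1 M HCl to pH 3
Reagents that add atoms: none
Why: SN2 demethylation of the hindered methyl ester by thiolate at the methyl carbon; no hydroxide is used, which avoids retro-aldol epimerisation at C3 and lactone opening, and the tertiary alkyl–oxygen carbon of the lactone cannot be attacked.

## Compound list

1 | 3-ethoxycyclohex-2-en-1-one | CCOC1=CC(=O)CCC1 | starting material
2 | 1-ethoxy-3-(trimethylsilyloxy)cyclohexa-1,3-diene | CCOC1=CC(O[Si](C)(C)C)=CCC1 | intermediate
3 | 2-[(4-methoxyphenyl)methoxy]acetaldehyde | COc1ccc(COCC=O)cc1 | starting material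
4 | (6S)-3-ethoxy-6-[(1S)-2-[(4-methoxyphenyl)methoxy]-1-(trimethylsilyloxy)ethyl]cyclohex-2-en-1-one | O=C1C=C(OCC)CC[C@H]1[C@H](O[Si](C)(C)C)COCc1ccc(OC)cc1 | intermediate
5 | (6S)-3-ethoxy-6-[(1S)-1-hydroxy-2-[(4-methoxyphenyl)methoxy]ethyl]cyclohex-2-en-1-one | O=C1C=C(OCC)CC[C@H]1[C@H](O)COCc1ccc(OC)cc1 | intermediate
6 | (6S)-3-ethoxy-6-[(1S)-2-[(4-methoxyphenyl)methoxy]-1-[tri(propan-2-yl)silyloxy]ethyl]cyclohex-2-en-1-one | O=C1C=C(OCC)CC[C@H]1[C@H](O[Si](C(C)C)(C(C)C)C(C)C)COCc1ccc(OC)cc1 | intermediate
7 | 3-bromoprop-1-yne | C#CCBr | starting material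
8 | (6S)-3-ethoxy-6-[(1S)-2-[(4-methoxyphenyl)methoxy]-1-[tri(propan-2-yl)silyloxy]ethyl]-1-(prop-2-yn-1-yl)cyclohex-2-en-1-ol (both C1 epimers) | C#CCC1(O)C=C(OCC)CC[C@H]1[C@H](O[Si](C(C)C)(C(C)C)C(C)C)COCc1ccc(OC)cc1 | intermediate
9 | (4R)-4-[(1S)-2-[(4-methoxyphenyl)methoxy]-1-[tri(propan-2-yl)silyloxy]ethyl]-3-(prop-2-yn-1-yl)cyclohex-2-en-1-one | C#CCC1=CC(=O)CC[C@H]1[C@H](O[Si](C(C)C)(C(C)C)C(C)C)COCc1ccc(OC)cc1 | intermediate
10 | trimethyl(prop-2-en-1-yl)silane | C=CC[Si](C)(C)C | starting material
11 | (3S,4R)-4-[(1S)-2-[(4-methoxyphenyl)methoxy]-1-[tri(propan-2-yl)silyloxy]ethyl]-3-(prop-2-en-1-yl)-3-(prop-2-yn-1-yl)cyclohexan-1-one (allyl trans to the side chain) | C#CC[C@@]1(CC=C)CC(=O)CC[C@H]1[C@H](O[Si](C(C)C)(C(C)C)C(C)C)COCc1ccc(OC)cc1 | intermediate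
12 | 2-[(1R,2R)-2-[(1S)-2-[(4-methoxyphenyl)methoxy]-1-[tri(propan-2-yl)silyloxy]ethyl]-5-oxo-1-(prop-2-yn-1-yl)cyclohexyl]acetaldehyde | C#CC[C@@]1(CC=O)CC(=O)CC[C@H]1[C@H](O[Si](C(C)C)(C(C)C)C(C)C)COCc1ccc(OC)cc1 | intermediate
13 | 2-[(1S,2R)-2-[(1S)-2-[(4-methoxyphenyl)methoxy]-1-[tri(propan-2-yl)silyloxy]ethyl]-5-oxo-1-(prop-2-yn-1-yl)cyclohexyl]acetic acid | C#CC[C@@]1(CC(=O)O)CC(=O)CC[C@H]1[C@H](O[Si](C(C)C)(C(C)C)C(C)C)COCc1ccc(OC)cc1 | intermediate
14 | methyl 2-[(1S,2R)-2-[(1S)-2-[(4-methoxyphenyl)methoxy]-1-[tri(propan-2-yl)silyloxy]ethyl]-5-oxo-1-(prop-2-yn-1-yl)cyclohexyl]acetate | C#CC[C@@]1(CC(=O)OC)CC(=O)CC[C@H]1[C@H](O[Si](C(C)C)(C(C)C)C(C)C)COCc1ccc(OC)cc1 | intermediate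
15 | methyl 2-[5-hydroxy-6-methylidene-2-[(1S)-2-[(4-methoxyphenyl)methoxy]-1-[tri(propan-2-yl)silyloxy]ethyl]bicyclo[3.2.1]octan-1-yl]acetate (rings C and D; C9 side chain equatorial, H9 anti to the C15–C16 bridge) | C=C1C[C@@]2(CC(=O)OC)C[C@]1(O)CC[C@H]2[C@H](O[Si](C(C)C)(C(C)C)C(C)C)COCc1ccc(OC)cc1 | intermediate
16 | C13 methoxymethyl ether of 15 | C=C1C[C@@]2(CC(=O)OC)C[C@]1(OCOC)CC[C@H]2[C@H](O[Si](C(C)C)(C(C)C)C(C)C)COCc1ccc(OC)cc1 | intermediate
17 | C5 primary alcohol (16 without the 4-methoxybenzyl group) | C=C1C[C@@]2(CC(=O)OC)C[C@]1(OCOC)CC[C@H]2[C@H](O[Si](C(C)C)(C(C)C)C(C)C)CO | intermediate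
18 | C5 primary iodide | C=C1C[C@@]2(CC(=O)OC)C[C@]1(OCOC)CC[C@H]2[C@H](O[Si](C(C)C)(C(C)C)C(C)C)CI | intermediate
19 | tricyclic ester (rings B, C, D): C7 methyl ester on C6 cis to C15; C10 tri(propan-2-yl)silyl ether; C13 methoxymethyl ether; C16 methylidene; H9 anti to C15 | C=C1C[C@@]23C[C@]1(OCOC)CC[C@H]2[C@H](O[Si](C(C)C)(C(C)C)C(C)C)C[C@H]3C(=O)OC | intermediate
20 | C10 alcohol of the tricyclic ester | C=C1C[C@@]23C[C@]1(OCOC)CC[C@H]2[C@H](O)C[C@H]3C(=O)OC | intermediate
21 | tricyclic C10 ketone (C7 methyl ester cis to C15; H9 anti to C15; C13 methoxymethyl ether; C16 methylidene) | C=C1C[C@@]23C[C@]1(OCOC)CC[C@H]2C(=O)C[C@H]3C(=O)OC | intermediate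
22 | tert-butyl 2-bromoacetate | CC(C)(C)OC(=O)CBr | starting material
23 | keto diester: 21 with CH2CO2t-Bu on C5, trans to the C7 ester | C=C1C[C@@]23C[C@]1(OCOC)CC[C@H]2C(=O)[C@H](CC(=O)OC(C)(C)C)[C@H]3C(=O)OC | intermediate
24 | ethenylmagnesium bromide | C=C[Mg]Br | starting material
25 | tertiary allylic alcohols: C10 hydroxyl and vinyl, both C10 epimers | C=C1C[C@@]23C[C@]1(OCOC)CC[C@H]2C(O)(C=C)[C@H](CC(=O)OC(C)(C)C)[C@H]3C(=O)OC | intermediate
26 | primary allylic alcohol: C10=C1 alkylidene, C2 hydroxyl (E and Z) | C=C1C[C@@]23C[C@]1(OCOC)CC[C@H]2C(=CCO)[C@H](CC(=O)OC(C)(C)C)[C@H]3C(=O)OC | intermediate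
27 | tert-butyldimethylsilyl ether of 26 (E and Z) | C=C1C[C@@]23C[C@]1(OCOC)CC[C@H]2C(=CCO[Si](C)(C)C(C)(C)C)[C@H](CC(=O)OC(C)(C)C)[C@H]3C(=O)OC | intermediate
28 | iodolactone: 19,10-lactone, lactone oxygen cis to C4; iodine on C1 (both epimers) | C=C1C[C@@]23C[C@]1(OCOC)CC[C@H]2[C@]1(C(I)CO[Si](C)(C)C(C)(C)C)OC(=O)C[C@@H]1[C@H]3C(=O)OC | intermediate
29 | lactone with C10–CH2CH2OSi(t-Bu)Me2 arm and C4 methylene | C=C1C[C@@]23C[C@]1(OCOC)CC[C@H]2[C@]1(CCO[Si](C)(C)C(C)(C)C)OC(=O)C[C@@H]1[C@H]3C(=O)OC | intermediate
30 | α-methyl lactone (methyl on the convex face of C4) | C=C1C[C@@]23C[C@]1(OCOC)CC[C@H]2[C@]1(CCO[Si](C)(C)C(C)(C)C)OC(=O)[C@@H](C)[C@@H]1[C@H]3C(=O)OC | intermediate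
31 | hydroxymethyl lactone: C4 quaternary, C3 hydroxymethyl syn to the C1 arm, C18 methyl syn to C6 | C=C1C[C@@]23C[C@]1(OCOC)CC[C@H]2[C@]1(CCO[Si](C)(C)C(C)(C)C)OC(=O)[C@@](C)(CO)[C@@H]1[C@H]3C(=O)OC | intermediate
32 | seco-ring-A diol (C2 and C3 primary alcohols) | C=C1C[C@@]23C[C@]1(OCOC)CC[C@H]2[C@]1(CCO)OC(=O)[C@@](C)(CO)[C@@H]1[C@H]3C(=O)OC | intermediate
33 | seco-ring-A lactone dialdehyde | C=C1C[C@@]23C[C@]1(OCOC)CC[C@H]2[C@]1(CC=O)OC(=O)[C@@](C)(C=O)[C@@H]1[C@H]3C(=O)OC | intermediate
34 | target as C7 methyl ester and C13 methoxymethyl ether | C=C1C[C@@]23C[C@]1(OCOC)CC[C@H]2[C@]12C[C@@H](O)[C@@H](O)[C@](C)(C(=O)O1)[C@@H]2[C@H]3C(=O)OC | intermediate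
35 | methyl ester of the target | C=C1C[C@@]23C[C@]1(O)CC[C@H]2[C@]12C[C@@H](O)[C@@H](O)[C@](C)(C(=O)O1)[C@@H]2[C@H]3C(=O)OC | intermediate
36 | CNP0265952.3 | C=C1C[C@@]23C[C@]1(O)CC[C@H]2[C@]12C[C@@H](O)[C@@H](O)[C@](C)(C(=O)O1)[C@@H]2[C@H]3C(=O)O | target

## Step count and least certain steps

Total step count: 26. Longest linear sequence: 26 steps (1 to 36); 3, 7, 10, 22 and 24 are bought.

**Step 24 (key step).** The coupling may pass through the rotamer of the C3 aldehyde in which samarium is chelated by the lactone carbonyl, which would give the trans-diequatorial diol (epimer at C3). The aldehydes may also simply be reduced, or the lactone may open by elimination from the C2 aldehyde. Simple reduction returns 32, which goes through step 23 again. The fallback for the wrong C3 configuration sets out from 33 and returns to 34. The epimeric diol F1 is silylated at the less hindered C2 hydroxyl (t-BuMe2SiCl, imidazole) to F2. F2 is oxidised with Dess–Martin periodinane to the 3-ketone F3. F3 is reduced with KBH(s-Bu)3 at −78 °C, which attacks from the equatorial direction and gives the axial C3 alcohol F4. F4 is desilylated with Bu4NF/AcOH to 34. C3 is then set by hydride delivery and no longer by the coupling.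

**Step 2.** Enantio- or diastereoselection with a cyclic dienol silane may be insufficient, or the syn/anti sense may be opposite to the one assumed, which would put C9 in the mirror-image series (the other ligand enantiomer is then used).

**Step 5.** The 4-methoxybenzyl or silyl ether may be lost to TiCl4, or the anti selectivity may be incomplete. The fallback sets out from 9 and returns directly to 14, bypassing 11–13. It is a Mukaiyama–Michael addition of 1-methoxy-1-(trimethylsilyloxy)ethene at −78 °C under catalysis by Me3SiOTf, with aqueous work-up. It follows the same facial course and makes no new isolated compound.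

**Step 18.** The tert-butyl ester may participate too slowly, so that iodine is consumed at the C16 alkene or the iodonium ion reverts without closure. The fallback sets out from 27 and returns to 29. The tert-butyl ester is cleaved on silica gel in refluxing toluene to the acid F5. F5 is cyclised with PhSeCl in CH2Cl2 at −78 °C to the phenylselenolactone F6, with the same regiochemistry and the same tether-enforced face. F6 is reduced with Bu3SnH/AIBN to 29.

**Step 21.** Deprotonation may compete at C6, the aldol may reverse on work-up with loss of formaldehyde, or the electrophile may enter on the concave face. The fallback sets out from 30 and returns to 32. The lactone enolate is alkylated irreversibly with 2-(trimethylsilyl)ethoxymethyl chloride to F7. Bu4NF in DMPU at 50 °C then removes both silicon-based groups.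

## Further compounds

F1 | step 24 | C3-epimeric (trans-diequatorial) 2,3-diol, otherwise as 34 | C=C1C[C@@]23C[C@]1(OCOC)CC[C@H]2[C@]12C[C@@H](O)[C@H](O)[C@](C)(C(=O)O1)[C@@H]2[C@H]3C(=O)OC
F2 | step 24 | C2 tert-butyldimethylsilyl ether of F1 | C=C1C[C@@]23C[C@]1(OCOC)CC[C@H]2[C@]12C[C@@H](O[Si](C)(C)C(C)(C)C)[C@H](O)[C@](C)(C(=O)O1)[C@@H]2[C@H]3C(=O)OC
F3 | step 24 | 3-ketone with C2 silyl ether | C=C1C[C@@]23C[C@]1(OCOC)CC[C@H]2[C@]12C[C@@H](O[Si](C)(C)C(C)(C)C)C(=O)[C@](C)(C(=O)O1)[C@@H]2[C@H]3C(=O)OC
F4 | step 24 | C2 tert-butyldimethylsilyl ether of 34 | C=C1C[C@@]23C[C@]1(OCOC)CC[C@H]2[C@]12C[C@@H](O[Si](C)(C)C(C)(C)C)[C@@H](O)[C@](C)(C(=O)O1)[C@@H]2[C@H]3C(=O)OC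
F0 | step 5 | none | none
F5 | step 18 | C19 carboxylic acid corresponding to 27 | C=C1C[C@@]23C[C@]1(OCOC)CC[C@H]2C(=CCO[Si](C)(C)C(C)(C)C)[C@H](CC(=O)O)[C@H]3C(=O)OC
F6 | step 18 | phenylselenolactone (selenium on C1, lactone as in 28) | C=C1C[C@@]23C[C@]1(OCOC)CC[C@H]2[C@]1(C([Se]c2ccccc2)CO[Si](C)(C)C(C)(C)C)OC(=O)C[C@@H]1[C@H]3C(=O)OC
F7 | step 21 | 2-(trimethylsilyl)ethoxymethyl ether of 31 | C=C1C[C@@]23C[C@]1(OCOC)CC[C@H]2[C@]1(CCO[Si](C)(C)C(C)(C)C)OC(=O)[C@@](C)(COCC[Si](C)(C)C)[C@@H]1[C@H]3C(=O)OC
A1 | alternative 1 | tetracyclic cycloadduct with C10 and C3 trimethylsilyl ethers, C1=C2 alkene, C16 dioxolane, C7 as methoxymethyl-protected alcohol | C1COC2(O1)C[C@@]34C[C@]2(OCOC)CC[C@H]3[C@@]3(O[Si](C)(C)C)C=C[C@@H](O[Si](C)(C)C)[C@](C)(C(=O)OC)[C@@H]3[C@H]4COCOC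
A2 | alternative 2 | benzo-fused B/C/D diketone with quaternary C8 (C6 and C16 ketones, C19 methyl ester on the aromatic ring) | O=C1C[C@@]23C[C@]1(OCOC)CC[C@H]2c1cccc(C(=O)OC)c1C3=O
A3 | alternative 3 | tetracyclic 19,10-lactone 3,11-diketone with C16 dioxolane and C7 tert-butyl ester | C1COC2(O1)C[C@@]34C[C@]2(OCOC)CC(=O)[C@H]3[C@]35CCC(=O)[C@](C)(C(=O)O3)[C@@H]5[C@H]4C(=O)OC(C)(C)C
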